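**Retrosynthetic overview**
1. The central C15–C15' single bond is cut by a Stille coupling into two C20 halves: an alkenylstannane carrying the cyclohexadienylidene ring and an alkenyl iodide carrying the hydroxylated ring. Each half is cut at C10=C11 (Horner–Wadsworth–Emmons) into a C14 retro-aldehyde and one common C6 stannyl dienyl phosphonate.
2. Both C14 aldehydes come from one compound: the hydroxy aldehyde is used as such for the hydroxylated half and is dehydrated (syn elimination of C3–OH) for the other half.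
3. The six-membered ring (C1'–C6') is closed at C5'–C6'. This bond is the central σ-bond of the s-trans diene C4'=C5'(CH3)–C6'=C7' (endocyclic trisubstituted alkene next to the exocyclic alkylidene), so it maps onto a (Z)-alkenyl iodide at C5' and an alkyne C6'≡C7' joined by the tether C3'–C2'–C1'(CH3)2. A reductive 6-exo-dig carbopalladation makes the bond and both alkenes of the retro diene with defined geometry.
4. The acyclic iodo-dienyne is built linearly from isopropylidene Meldrum's acid, ethynyl- and propynylmagnesium bromide and 3-ethoxymethacrolein; C3' is set by asymmetric transfer hydrogenation of an ynone, and the (Z)-iodide by directed hydroalumination/iodination.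
5. Ring order: the hydroxylated ring is the only ring made by C–C bond formation (step 9); the second ring is the same ring, desaturated at C2=C3 in step 16; the halves are joined last.

Key step: step 9

Remark: carotenoid numbering is used (ring C1–C6, chain C7–C15, primed locants for the hydroxylated half); the carbinol carbon C3' is S, and at each ring the chain carbon C8/C8' lies cis to the gem-dimethyl carbon C1/C1'.

Step 1
Reactants: 1 2,2-dimethyl-5-(propan-2-ylidene)-1,3-dioxane-4,6-dione (isopropylidene Meldrum's acid); 2 ethynylmagnesium bromide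
Product: 3 2,2-dimethyl-5-(2-methylbut-3-yn-2-yl)-1,3-dioxane-4,6-dione
Conditions: THF, −20 °C to rt; then 1 M HCl
Reagents that add atoms: none
Why: Conjugate (1,4-) addition of an alkynyl Grignard reagent to the doubly activated alkylidene Meldrum's acid should create the quaternary propargylic carbon C1' with its two methyl groups, and no stereocenter is formed.

Step 2
Reactants: 3 2,2-dimethyl-5-(2-methylbut-3-yn-2-yl)-1,3-dioxane-4,6-dione
Product: 5 3,3-dimethylpent-4-ynoic acid, via substituted malonic acid 4 (not isolated)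
Conditions: DMF/H2O (10:1), 100 °C
Reagents that add atoms: water (O)
Why: Hydrolytic opening of the Meldrum's acid ring followed by thermal malonic acid decarboxylation should leave the mono-acid.

Step 3
Reactants: 5 3,3-dimethylpent-4-ynoic acid
Product: 7 N-methoxy-N,3,3-trimethylpent-4-ynamide, via acyl imidazolide 6 (not isolated)
Conditions: 1,1'-carbonyldiimidazole, CH2Cl2, rt; then MeNH(OMe)·HCl, rt
Reagents that add atoms: N,O-dimethylhydroxylamine hydrochloride (CNOC.Cl)
Why: Weinreb amide formation through the acyl imidazolide should give an acyl donor that stops at the ketone stage in step 6.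

Step 4
Reactants: 7 N-methoxy-N,3,3-trimethylpent-4-ynamide; 8 (E)-3-ethoxy-2-methylprop-2-enal (3-ethoxymethacrolein)
Product: 10 (6E)-N-methoxy-N,3,3,7-tetramethyl-8-oxooct-6-en-4-ynamide, via propargylic alcohol adduct 9 (not isolated)
Conditions: LiN(SiMe3)2, THF, −78 °C; 8, −78 to −20 °C; then 1 M HCl, THF, rt
Reagents that add atoms: water (O)
Why: 1,2-Addition of the lithium acetylide to the vinylogous formate 8 and acid-induced hydrolysis/allylic transposition with loss of ethanol (formyl-olefination with a 3-alkoxyacrolein) should give the thermodynamically preferred (E)-2-methyl-2-en-4-ynal, since the alkyne C–H is the most acidic site and the acetylide should add to the aldehyde faster than to a Weinreb amide at low temperature.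

Step 5
Reactants: 10 (6E)-N-methoxy-N,3,3,7-tetramethyl-8-oxooct-6-en-4-ynamide
Product: 11 (6E)-N,8,8-trimethoxy-N,3,3,7-tetramethyloct-6-en-4-ynamide
Conditions: HC(OMe)3, MeOH, pyridinium p-toluenesulfonate (cat.), rt
Reagents that add atoms: trimethyl orthoformate (COC(OC)OC); methanol (CO)
Why: Acid-catalysed acetalisation masks the aldehyde against the Grignard and hydride reagents of steps 6 to 8.

Step 6
Reactants: 11 (6E)-N,8,8-trimethoxy-N,3,3,7-tetramethyloct-6-en-4-ynamide; 12 prop-1-yn-1-ylmagnesium bromide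
Product: 13 (9E)-11,11-dimethoxy-6,6,10-trimethylundec-9-ene-2,7-diyn-4-one
Conditions: THF, 0 °C to rt; then aq. NH4Cl
Reagents that add atoms: none
Why: Weinreb ketone synthesis should stop at the ynone because of the stable magnesium chelate, and as the substrate alkyne is now internal no acetylide exchange can compete.

Step 7
Reactants: 13 (9E)-11,11-dimethoxy-6,6,10-trimethylundec-9-ene-2,7-diyn-4-one
Product: 14 (4S,9E)-11,11-dimethoxy-6,6,10-trimethylundec-9-ene-2,7-diyn-4-ol
Conditions: Ru[(S,S)-TsDPEN](p-cymene) (1 mol %), iPrOH, rt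
Reagents that add atoms: none
Why: Noyori asymmetric transfer hydrogenation of the alkynyl ketone with the (S,S)-TsDPEN ruthenium catalyst should deliver hydride to the face that gives the (S)-propargylic alcohol (the alkynyl group takes the role of the aryl group of acetophenone), which sets the only stereocenter of the target, C3'.

Step 8
Reactants: 14 (4S,9E)-11,11-dimethoxy-6,6,10-trimethylundec-9-ene-2,7-diyn-4-ol
Product: 16 (2Z,4S,9E)-2-iodo-11,11-dimethoxy-6,6,10-trimethylundeca-2,9-dien-7-yn-4-ol, via cyclic alkenylaluminate 15 (not isolated)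
Conditions: NaAlH2(OCH2CH2OMe)2 (Red-Al), THF, 0 °C to rt; then I2, THF, −78 to 0 °C
Reagents that add atoms: iodine (II)
Why: Hydroxyl-directed trans-hydroalumination of the propargylic alcohol places aluminium on the distal alkyne carbon inside a five-membered oxa-alumina ring, and iodinolysis with retention should give the (Z)-3-iodo allylic alcohol (iodine cis to the carbinol carbon), while the remote enyne has no directing hydroxyl and should remain.

Step 9
Reactants: 16 (2Z,4S,9E)-2-iodo-11,11-dimethoxy-6,6,10-trimethylundeca-2,9-dien-7-yn-4-ol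
Product: 19 (1S,4E)-4-[(2E)-4,4-dimethoxy-3-methylbut-2-en-1-ylidene]-3,5,5-trimethylcyclohex-2-en-1-ol, via alkenylpalladium iodide 17 (not isolated), via dienylpalladium iodide 18 (not isolated)
Conditions: Pd(OAc)2 (5 mol %), PPh3 (15 mol %), HCO2Na (2 equiv), DMF, 70 °C
Reagents that add atoms: none
Why: Oxidative addition of zerovalent palladium into the C5'–I bond with retention gives the divalent alkenylpalladium iodide 17, which adds syn across the tethered alkyne to form the C5'–C6' bond and dienylpalladium iodide 18; formate then replaces iodide, loses CO2, and the palladium hydride reductively eliminates the C7'–H bond with retention. The closest known reaction type is the palladium-catalysed cyclisation of alkenyl halides onto alkynes with formate (hydride) capture, the reductive variant of the intramolecular Heck reaction. The six-membered ring C1'–C6' closes in the 6-exo-dig mode, with the alkene of the alkenyl iodide becoming endocyclic (C4'=C5') and the former alkyne exocyclic (C6'=C7'). No new stereocenter arises and C3' is untouched; the geometry of the new C6'=C7' bond follows from the syn addition, which puts palladium and then hydrogen cis to C5' and so the chain carbon C8' cis to the gem-dimethyl carbon C1', as in the target. The step needs cyclisation to outrun formate reduction of 17 and 6-exo to beat 7-endo closure: the (Z)-iodide holds palladium next to the tether, the gem-dimethyl group at C1' compresses the chain (Thorpe–Ingold effect), and the conjugated enyne is an activated acceptor. Both carbons that are joined start as electrophilic unsaturated carbons, so the step is formally a reductive coupling with formate as terminal reductant, and it turns an acyclic, non-conjugated iodo-dienyne into the complete retro end-group chromophore.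

Step 10
Reactants: 19 (1S,4E)-4-[(2E)-4,4-dimethoxy-3-methylbut-2-en-1-ylidene]-3,5,5-trimethylcyclohex-2-en-1-ol
Product: 20 (2E)-4-[(1E,4S)-4-hydroxy-2,6,6-trimethylcyclohex-2-en-1-ylidene]-2-methylbut-2-enal
Conditions: pyridinium p-toluenesulfonate (cat.), acetone/H2O (10:1), rt
Reagents that add atoms: water (O)
Why: Mild acetal hydrolysis should free the aldehyde faster than the allylic C3' alcohol can ionise, so the stereocenter is kept.

Step 11
Reactants: 21 (E)-3-methylpent-2-en-4-yn-1-ol
Product: 22 (2E,4E)-3-methyl-5-(tributylstannyl)penta-2,4-dien-1-ol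
Conditions: Bu3SnH, PdCl2(PPh3)2 (2 mol %), THF, 0 °C
Reagents that add atoms: tributyltin hydride (CCCC[SnH](CCCC)CCCC)
Why: Palladium-catalysed syn hydrostannation of the terminal alkyne of the conjugated enyne should give the (E)-alkenylstannane with tin on the less hindered terminal carbon.

Step 12
Reactants: 22 (2E,4E)-3-methyl-5-(tributylstannyl)penta-2,4-dien-1-ol
Product: 23 tributyl[(1E,3E)-5-bromo-3-methylpenta-1,3-dien-1-yl]stannane
Conditions: CBr4, PPh3, CH2Cl2, −20 °C
Reagents that add atoms: carbon tetrabromide (BrC(Br)(Br)Br)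
Why: The Appel reaction converts the primary allylic alcohol to the bromide under neutral conditions that the alkenylstannane tolerates.

Step 13
Reactants: 23 tributyl[(1E,3E)-5-bromo-3-methylpenta-1,3-dien-1-yl]stannane
Product: 24 diethyl [(2E,4E)-3-methyl-5-(tributylstannyl)penta-2,4-dien-1-yl]phosphonate
Conditions: P(OEt)3 (neat), 100 °C
Reagents that add atoms: triethyl phosphite (CCOP(OCC)OCC)
Why: The Michaelis–Arbuzov reaction of the primary allylic bromide should give the allylic phosphonate by substitution at the α-carbon.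

Step 14
Reactants: 20 (2E)-4-[(1E,4S)-4-hydroxy-2,6,6-trimethylcyclohex-2-en-1-ylidene]-2-methylbut-2-enal; 24 diethyl [(2E,4E)-3-methyl-5-(tributylstannyl)penta-2,4-dien-1-yl]phosphonate
Product: 25 (1S,4E)-4-[(2E,4E,6E,8E)-3,7-dimethyl-9-(tributylstannyl)nona-2,4,6,8-tetraen-1-ylidene]-3,5,5-trimethylcyclohex-2-en-1-ol
Conditions: 24 (2.5 equiv), LiN(SiMe3)2 (2.4 equiv), THF/DMPU, −78 °C; then 20, −78 to 0 °C
Reagents that add atoms: none
Why: Horner–Wadsworth–Emmons olefination with the lithiated allylic phosphonate should form the C10'=C11' bond with E geometry, the excess of anion covering the free hydroxyl.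

Step 15
Reactants: 25 (1S,4E)-4-[(2E,4E,6E,8E)-3,7-dimethyl-9-(tributylstannyl)nona-2,4,6,8-tetraen-1-ylidene]-3,5,5-trimethylcyclohex-2-en-1-ol
Product: 26 (1S,4E)-4-[(2E,4E,6E,8E)-9-iodo-3,7-dimethylnona-2,4,6,8-tetraen-1-ylidene]-3,5,5-trimethylcyclohex-2-en-1-ol
Conditions: I2, CH2Cl2, −78 to −20 °C, dark
Reagents that add atoms: iodine (II)
Why: Iododestannylation (ipso substitution with retention) should give the (E)-alkenyl iodide needed as the electrophile of the final coupling.

Step 16
Reactants: 20 (2E)-4-[(1E,4S)-4-hydroxy-2,6,6-trimethylcyclohex-2-en-1-ylidene]-2-methylbut-2-enal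
Product: 28 (2E)-2-methyl-4-[(1Z)-2,6,6-trimethylcyclohexa-2,4-dien-1-ylidene]but-2-enal, via sulfamate ester 27 (not isolated)
Conditions: methyl N-(triethylammoniosulfonyl)carbamate (Burgess reagent), benzene, rt to 50 °C
Reagents that add atoms: none
Why: Burgess dehydration is a syn elimination of the sulfamate ester, and because the only β-hydrogens on sp3 carbon sit on C2 it should place the new double bond at C2=C3 and give the conjugated cyclohexadienylidene ring, the electron-poor trienal disfavouring ionisation.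

Step 17
Reactants: 28 (2E)-2-methyl-4-[(1Z)-2,6,6-trimethylcyclohexa-2,4-dien-1-ylidene]but-2-enal; 24 diethyl [(2E,4E)-3-methyl-5-(tributylstannyl)penta-2,4-dien-1-yl]phosphonate
Product: 29 tributyl{(1E,3E,5E,7E)-3,7-dimethyl-9-[(1Z)-2,6,6-trimethylcyclohexa-2,4-dien-1-ylidene]nona-1,3,5,7-tetraen-1-yl}stannane
Conditions: 24 (1.3 equiv), LiN(SiMe3)2 (1.25 equiv), THF/DMPU, −78 to 0 °C
Reagents that add atoms: none
Why: The same Horner–Wadsworth–Emmons olefination should form the C10=C11 bond with E geometry, the pre-formed phosphonate anion adding to the aldehyde faster than it can deprotonate the ring methyl group.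

Step 18
Reactants: 29 tributyl{(1E,3E,5E,7E)-3,7-dimethyl-9-[(1Z)-2,6,6-trimethylcyclohexa-2,4-dien-1-ylidene]nona-1,3,5,7-tetraen-1-yl}stannane; 26 (1S,4E)-4-[(2E,4E,6E,8E)-9-iodo-3,7-dimethylnona-2,4,6,8-tetraen-1-ylidene]-3,5,5-trimethylcyclohex-2-en-1-ol
Product: 30 (1S,4E)-3,5,5-trimethyl-4-[(2E,4E,6E,8E,10E,12E,14E,16E)-3,7,12,16-tetramethyl-18-[(1Z)-2,6,6-trimethylcyclohexa-2,4-dien-1-ylidene]octadeca-2,4,6,8,10,12,14,16-octaen-1-ylidene]cyclohex-2-en-1-ol
Conditions: Pd2(dba)3 (2.5 mol %), AsPh3 (20 mol %), N-methylpyrrolidone, rt to 40 °C, dark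
Reagents that add atoms: none
Why: Stille coupling of the alkenyl iodide with the alkenylstannane proceeds with retention at both carbons and should form the central C15–C15' single bond under neutral conditions that the free hydroxyl and the polyene tolerate.

**Compound list**
1 | 2,2-dimethyl-5-(propan-2-ylidene)-1,3-dioxane-4,6-dione | CC(C)=C1C(=O)OC(C)(C)OC1=O | starting material
2 | ethynylmagnesium bromide | C#C[Mg]Br | starting material
3 | 2,2-dimethyl-5-(2-methylbut-3-yn-2-yl)-1,3-dioxane-4,6-dione | C#CC(C)(C)C1C(=O)OC(C)(C)OC1=O | intermediate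
4 | 2-(2-methylbut-3-yn-2-yl)propanedioic acid (not isolated) | C#CC(C)(C)C(C(=O)O)C(=O)O | intermediate
5 | 3,3-dimethylpent-4-ynoic acid | C#CC(C)(C)CC(=O)O | intermediate
6 | 1-(3,3-dimethylpent-4-ynoyl)-1H-imidazole (not isolated) | C#CC(C)(C)CC(=O)n1ccnc1 | intermediate
7 | N-methoxy-N,3,3-trimethylpent-4-ynamide | C#CC(C)(C)CC(=O)N(C)OC | intermediate
8 | (E)-3-ethoxy-2-methylprop-2-enal | CCO/C=C(\C)C=O | starting material
9 | (7E)-8-ethoxy-6-hydroxy-N-methoxy-N,3,3,7-tetramethyloct-7-en-4-ynamide, racemic at the carbinol (not isolated) | CCO/C=C(\C)C(O)C#CC(C)(C)CC(=O)N(C)OC | intermediate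
10 | (6E)-N-methoxy-N,3,3,7-tetramethyl-8-oxooct-6-en-4-ynamide | CON(C)C(=O)CC(C)(C)C#C/C=C(\C)C=O | intermediate
11 | (6E)-N,8,8-trimethoxy-N,3,3,7-tetramethyloct-6-en-4-ynamide | CON(C)C(=O)CC(C)(C)C#C/C=C(\C)C(OC)OC | intermediate
12 | prop-1-yn-1-ylmagnesium bromide | CC#C[Mg]Br | starting material
13 | (9E)-11,11-dimethoxy-6,6,10-trimethylundec-9-ene-2,7-diyn-4-one | CC#CC(=O)CC(C)(C)C#C/C=C(\C)C(OC)OC | intermediate
14 | (4S,9E)-11,11-dimethoxy-6,6,10-trimethylundec-9-ene-2,7-diyn-4-ol | CC#C[C@@H](O)CC(C)(C)C#C/C=C(\C)C(OC)OC | intermediate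
15 | sodium salt of the cyclic alkenylaluminate from 14: five-membered ring O–Al–C(CH3)=CH–CH, two 2-methoxyethoxy groups on aluminium (not isolated) | CC1=C[C@H](CC(C)(C)C#C/C=C(\C)C(OC)OC)O[Al-]1(OCCOC)OCCOC.[Na+] | intermediate
16 | (2Z,4S,9E)-2-iodo-11,11-dimethoxy-6,6,10-trimethylundeca-2,9-dien-7-yn-4-ol | C/C(I)=C/[C@@H](O)CC(C)(C)C#C/C=C(\C)C(OC)OC | intermediate
17 | divalent alkenylpalladium iodide from oxidative addition of 16, phosphine ligands omitted (not isolated) | C/C([Pd]I)=C/[C@@H](O)CC(C)(C)C#C/C=C(\C)C(OC)OC | intermediate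
18 | cyclised divalent dienylpalladium iodide, palladium on C7' cis to C5', phosphine ligands omitted (not isolated) | COC(OC)/C(C)=C/C([Pd]I)=C1/C(C)=C[C@@H](O)CC1(C)C | intermediate
19 | (1S,4E)-4-[(2E)-4,4-dimethoxy-3-methylbut-2-en-1-ylidene]-3,5,5-trimethylcyclohex-2-en-1-ol | COC(OC)/C(C)=C/C=C1/C(C)=C[C@@H](O)CC1(C)C | intermediate
20 | (2E)-4-[(1E,4S)-4-hydroxy-2,6,6-trimethylcyclohex-2-en-1-ylidene]-2-methylbut-2-enal | O=C/C(C)=C/C=C1/C(C)=C[C@@H](O)CC1(C)C | intermediate
21 | (E)-3-methylpent-2-en-4-yn-1-ol | C#C/C(C)=C/CO | starting material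
22 | (2E,4E)-3-methyl-5-(tributylstannyl)penta-2,4-dien-1-ol | CCCC[Sn](CCCC)(CCCC)/C=C/C(C)=C/CO | intermediate
23 | tributyl[(1E,3E)-5-bromo-3-methylpenta-1,3-dien-1-yl]stannane | CCCC[Sn](CCCC)(CCCC)/C=C/C(C)=C/CBr | intermediate
24 | diethyl [(2E,4E)-3-methyl-5-(tributylstannyl)penta-2,4-dien-1-yl]phosphonate | CCCC[Sn](CCCC)(CCCC)/C=C/C(C)=C/CP(=O)(OCC)OCC | intermediate
25 | (1S,4E)-4-[(2E,4E,6E,8E)-3,7-dimethyl-9-(tributylstannyl)nona-2,4,6,8-tetraen-1-ylidene]-3,5,5-trimethylcyclohex-2-en-1-ol | CCCC[Sn](CCCC)(CCCC)/C=C/C(C)=C/C=C/C(C)=C/C=C1/C(C)=C[C@@H](O)CC1(C)C | intermediate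
26 | (1S,4E)-4-[(2E,4E,6E,8E)-9-iodo-3,7-dimethylnona-2,4,6,8-tetraen-1-ylidene]-3,5,5-trimethylcyclohex-2-en-1-ol | I/C=C/C(C)=C/C=C/C(C)=C/C=C1/C(C)=C[C@@H](O)CC1(C)C | intermediate
27 | triethylammonium salt of the N-(methoxycarbonyl)sulfamate ester of 20 at the C3 oxygen (not isolated) | O=C/C(C)=C/C=C1/C(C)=C[C@@H](OS(=O)(=O)[N-]C(=O)OC)CC1(C)C.CC[NH+](CC)CC | intermediate
28 | (2E)-2-methyl-4-[(1Z)-2,6,6-trimethylcyclohexa-2,4-dien-1-ylidene]but-2-enal | O=C/C(C)=C/C=C1/C(C)=CC=CC1(C)C | intermediate
29 | tributyl{(1E,3E,5E,7E)-3,7-dimethyl-9-[(1Z)-2,6,6-trimethylcyclohexa-2,4-dien-1-ylidene]nona-1,3,5,7-tetraen-1-yl}stannane | CC1=CC=CC(C)(C)\C1=C/C=C(C)/C=C/C=C(C)/C=C/[Sn](CCCC)(CCCC)CCCC | intermediate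
30 | (1S,4E)-3,5,5-trimethyl-4-[(2E,4E,6E,8E,10E,12E,14E,16E)-3,7,12,16-tetramethyl-18-[(1Z)-2,6,6-trimethylcyclohexa-2,4-dien-1-ylidene]octadeca-2,4,6,8,10,12,14,16-octaen-1-ylidene]cyclohex-2-en-1-ol (CNP0202479.1) | CC1=CC=CC(C)(C)\C1=C/C=C(C)/C=C/C=C(C)/C=C/C=C/C(C)=C/C=C/C(C)=C/C=C1/C(C)=C[C@@H](O)CC1(C)C | target

**Totals**
Total step count: 18. Longest linear sequence: 13 steps (steps 1 to 10, then 16, 17 and 18; the path through steps 14 and 15 is equally long).

**Steps most likely to fail**

Step 9. The alkenylpalladium iodide 17 may be reduced by formate before it inserts the alkyne (hydrodeiodination of 16), or palladium hydride may isomerise the product polyene. The fallback removes hydride from the ring-closing event and makes the C7'–H bond afterwards. It sets out from 16, which would be heated with Me3Sn–SnMe3 and Pd(PPh3)4 in toluene at 80 °C, so that the same 6-exo-dig carbopalladation is ended by tin transfer. This should give (1S)-4-[(2E)-4,4-dimethoxy-3-methyl-1-(trimethylstannyl)but-2-en-1-ylidene]-3,5,5-trimethylcyclohex-2-en-1-ol F1, with tin cis to C5'. Treatment with 1 M HCl in THF at 0 °C should then replace tin by hydrogen with retention and hydrolyse the acetal in the same operation, so the fallback comes back to the route at 20.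

Step 16. The allylic sulfamate may ionise and give allylic transposition or carbamate formation instead of syn elimination, or regiocontrol may be lost towards the exocyclic methylene isomer. The fallback builds the C2=C3 bond through an enol triflate and sets out from 19. Oxidation of the allylic alcohol with MnO2 in CH2Cl2 should give (4E)-4-[(2E)-4,4-dimethoxy-3-methylbut-2-en-1-ylidene]-3,5,5-trimethylcyclohex-2-en-1-one F2. Kinetic enolisation at C2 with KN(SiMe3)2 in THF at −78 °C and trapping with PhNTf2 should give the cross-conjugated dienyl triflate (4Z)-4-[(2E)-4,4-dimethoxy-3-methylbut-2-en-1-ylidene]-3,3,5-trimethylcyclohexa-1,5-dien-1-yl trifluoromethanesulfonate F3. Palladium-catalysed formate reduction of the triflate (Pd(OAc)2, PPh3, Bu3N, HCO2H, DMF, 60 °C) should give (6Z)-6-[(2E)-4,4-dimethoxy-3-methylbut-2-en-1-ylidene]-1,5,5-trimethylcyclohexa-1,3-diene F4. Acetal hydrolysis under the conditions of step 10 brings the fallback back to the route at 28.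

Step 18. The stannane may homocouple or lose tin by protonation, and the two C20 polyenes may undergo E/Z isomerisation under palladium. The fallback is an end game by olefination only and sets out from 24. Oxidative homocoupling of the alkenylstannane with CuCl in DMF at rt should give tetraethyl [(2E,4E,6E,8E)-3,8-dimethyldeca-2,4,6,8-tetraene-1,10-diyl]bis(phosphonate) F5. Horner–Wadsworth–Emmons reaction of an excess of F5 (one equivalent of LiN(SiMe3)2) with 28 should give diethyl {(2E,4E,6E,8E,10E,12E)-3,8,12-trimethyl-14-[(1Z)-2,6,6-trimethylcyclohexa-2,4-dien-1-ylidene]tetradeca-2,4,6,8,10,12-hexaen-1-yl}phosphonate F6. A second Horner–Wadsworth–Emmons reaction of lithiated F6 with 20 forms C10'=C11' and comes back to the route at 30.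

**Further compounds**
F1 | step 9 | (1S)-4-[(2E)-4,4-dimethoxy-3-methyl-1-(trimethylstannyl)but-2-en-1-ylidene]-3,5,5-trimethylcyclohex-2-en-1-ol (tin cis to C5') | COC(OC)/C(C)=C/C([Sn](C)(C)C)=C1/C(C)=C[C@@H](O)CC1(C)C
F2 | step 16 | (4E)-4-[(2E)-4,4-dimethoxy-3-methylbut-2-en-1-ylidene]-3,5,5-trimethylcyclohex-2-en-1-one | COC(OC)/C(C)=C/C=C1/C(C)=CC(=O)CC1(C)C
F3 | step 16 | (4Z)-4-[(2E)-4,4-dimethoxy-3-methylbut-2-en-1-ylidene]-3,3,5-trimethylcyclohexa-1,5-dien-1-yl trifluoromethanesulfonate | COC(OC)/C(C)=C/C=C1/C(C)=CC(OS(=O)(=O)C(F)(F)F)=CC1(C)C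
F4 | step 16 | (6Z)-6-[(2E)-4,4-dimethoxy-3-methylbut-2-en-1-ylidene]-1,5,5-trimethylcyclohexa-1,3-diene | COC(OC)/C(C)=C/C=C1/C(C)=CC=CC1(C)C
F5 | step 18 | tetraethyl [(2E,4E,6E,8E)-3,8-dimethyldeca-2,4,6,8-tetraene-1,10-diyl]bis(phosphonate) | CCOP(=O)(OCC)C/C=C(C)/C=C/C=C/C(C)=C/CP(=O)(OCC)OCC
F6 | step 18 | diethyl {(2E,4E,6E,8E,10E,12E)-3,8,12-trimethyl-14-[(1Z)-2,6,6-trimethylcyclohexa-2,4-dien-1-ylidene]tetradeca-2,4,6,8,10,12-hexaen-1-yl}phosphonate | CC1=CC=CC(C)(C)\C1=C/C=C(C)/C=C/C=C(C)/C=C/C=C/C(C)=C/CP(=O)(OCC)OCC
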